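**Retrosynthetic overview**
- The target comes from its octa-O-methyl ether by BBr3; every phenol is carried as an OMe group that arrives with the building blocks.
- Each trans-2,3-diaryl dihydrofuran comes from acid closure of a p-methoxybenzylic carbinol, made from a lactol, made by oxidative cleavage of an (E)-propenyl group, itself the product of an aromatic Claisen rearrangement of a lactate-derived secondary allyl aryl ether (C8–aryl bond and C8 configuration by 1,3-chirality transfer; C7 follows as the trans isomer).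
- The seven-membered ring comes from Friedel–Crafts closure of the C7b cation of a 2,4-dimethoxystilbene onto the 8a-aryl ring (C7b set by C8a); the stilbene comes from a Heck reaction at an aryl bromide.
- The allyl aryl ethers come from Mitsunobu etherification of a phenol with methyl lactate (inversion), then one-pot reduction/Horner–Wadsworth–Emmons olefination; methyl (R)-lactate gives unit a, methyl (S)-lactate gives unit c, and the core is 5-bromoresorcinol.
- Ring order: the unit-a dihydrofuran, then the seven-membered ring, then the unit-c dihydrofuran (the 8c-aryl ring is brought in only after the Friedel–Crafts closure, so only the 8a-aryl ring can cyclise).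

Assumption and locants (one line): 2,4-dimethoxystyrene, the phosphonate, the Grignard reagent and both methyl lactates are taken as catalogue chemicals; oligostilbene locants with the unit letters a, b, c are used: C7a/C8a and C7c/C8c are the O–CH/CH carbons of the two dihydrofurans, each C7 carries a 4-oxyphenyl ring (the 7a-aryl and 7c-aryl rings), each C8 carries a 3,5-dioxyphenyl ring (the 8a-aryl ring, C9a–C14a, and the 8c-aryl ring), the central ring is C9b–C14b (C9b–C8b, C10b–C8a, C11b–O, C13b–O, C14b–C8c), C8b is the CH2 group and C7b is the CH that carries the 2,4-dioxyphenyl ring (the 7b-aryl ring).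

**Route**

Step 1
Reactants: 1 5-bromoresorcinol; 2 methyl (R)-lactate
Product: 3 methyl (2S)-2-(3-bromo-5-hydroxyphenoxy)propanoate
Conditions: PPh3, DIAD, THF, 0 °C to rt (1 in threefold excess, recovered)
Reagents that add atoms: none
Why: Mitsunobu etherification is an SN2 displacement at the lactate carbinol with clean inversion, so the (R)-lactate gives the (S)-aryloxypropanoate, and the excess of diol keeps it at mono-etherification.

Step 2
Reactants: 3 methyl (2S)-2-(3-bromo-5-hydroxyphenoxy)propanoate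
Product: 4 methyl (2S)-2-[3-bromo-5-(methoxymethoxy)phenoxy]propanoate
Conditions: MOMCl, K2CO3, acetone, rt
Reagents that add atoms: chloromethyl methyl ether, COCCl
Why: Williamson-type O-alkylation protects the second phenol under a carbonate base too weak to epimerise the α-aryloxy ester.

Step 3
Reactants: 4 methyl (2S)-2-[3-bromo-5-(methoxymethoxy)phenoxy]propanoate; 5 diethyl (3,5-dimethoxybenzyl)phosphonate
Product: 7 1-bromo-3-{[(2S,3E)-4-(3,5-dimethoxyphenyl)but-3-en-2-yl]oxy}-5-(methoxymethoxy)benzene, via aryloxypropanal 6 (not isolated)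
Conditions: i-Bu2AlH (1.1 equiv), CH2Cl2, −78 °C; then 5 + KN(SiMe3)2 in THF, −78 °C to rt
Reagents that add atoms: none
Why: The ester is reduced only to the aluminium hemiacetal, which releases the aldehyde in the presence of the phosphonate anion, so the Horner–Wadsworth–Emmons olefination gives the (E)-styrenyl ether before the α-stereocentre can epimerise.

Step 4
Reactants: 7 1-bromo-3-{[(2S,3E)-4-(3,5-dimethoxyphenyl)but-3-en-2-yl]oxy}-5-(methoxymethoxy)benzene
Product: 9 3-bromo-2-[(1S,2E)-1-(3,5-dimethoxyphenyl)but-2-en-1-yl]-5-(methoxymethoxy)phenol, via ortho-dienone 8 (not isolated)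
Conditions: PhNEt2, 185 °C, sealed tube
Reagents that add atoms: none
Why: The aromatic Claisen rearrangement ([3,3]-sigmatropic) runs through a chair transition state with the methyl group equatorial, which carries the C–O stereocentre suprafacially into the new C8a–C10b bond (S-ether gives C8a as in the target, new alkene E); the bromine and the meta-OMOM group both steer the shift to C10b, and the dienone tautomerises to the phenol.

Step 5
Reactants: 9 3-bromo-2-[(1S,2E)-1-(3,5-dimethoxyphenyl)but-2-en-1-yl]-5-(methoxymethoxy)phenol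
Product: 12 (3S)-4-bromo-3-(3,5-dimethoxyphenyl)-6-(methoxymethoxy)-2,3-dihydro-1-benzofuran-2-ol (both C2 epimers), via glycol 10 (not isolated), via hydroxy aldehyde 11 (not isolated)
Conditions: OsO4 (2 mol%), NaIO4, 2,6-lutidine, dioxane/H2O, rt
Reagents that add atoms: sodium periodate, [Na+].[O-]I(=O)(=O)=O (oxygen passed on by the OsO4 catalyst)
Why: Lemieux–Johnson cleavage (dihydroxylation, then periodate glycol cleavage) removes the lactate-derived carbons as acetaldehyde, and the aldehyde is trapped at once as the five-ring lactol, which protects the doubly benzylic C8a–H from enolisation.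

Step 6
Reactants: 12 (3S)-4-bromo-3-(3,5-dimethoxyphenyl)-6-(methoxymethoxy)-2,3-dihydro-1-benzofuran-2-ol; 13 4-methoxyphenylmagnesium bromide
Product: 15 (2S,3S)-4-bromo-3-(3,5-dimethoxyphenyl)-2-(4-methoxyphenyl)-6-(methoxymethoxy)-2,3-dihydro-1-benzofuran, via diol 14 (not isolated)
Conditions: 13 (3 equiv), CeCl3, THF, −78 to 0 °C; cold 1 M HCl quench; then p-TsOH·H2O (10 mol%), CH2Cl2, 0 °C
Reagents that add atoms: none
Why: The weakly basic organocerium reagent adds to the ring-opened aldehyde without enolising it, and a catalytic non-nucleophilic acid (which spares the MOM ether) ionises the p-methoxybenzylic carbinol so that the phenol closes the ring (SN1 cycloetherification) to the favoured 2,3-trans dihydrofuran, which sets C7a from C8a.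

Step 7
Reactants: 15 (2S,3S)-4-bromo-3-(3,5-dimethoxyphenyl)-2-(4-methoxyphenyl)-6-(methoxymethoxy)-2,3-dihydro-1-benzofuran; 16 2,4-dimethoxystyrene
Product: 17 (2S,3S)-3-(3,5-dimethoxyphenyl)-4-[(E)-2-(2,4-dimethoxyphenyl)ethenyl]-2-(4-methoxyphenyl)-6-(methoxymethoxy)-2,3-dihydro-1-benzofuran
Conditions: Pd(OAc)2, P(o-tol)3, NaOAc, DMA, 120 °C
Reagents that add atoms: none
Why: Mizoroki–Heck coupling of the aryl bromide with the terminal styrene gives the E-stilbene without touching a stereocentre.

Step 8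
Reactants: 17 (2S,3S)-3-(3,5-dimethoxyphenyl)-4-[(E)-2-(2,4-dimethoxyphenyl)ethenyl]-2-(4-methoxyphenyl)-6-(methoxymethoxy)-2,3-dihydro-1-benzofuran
Product: 19 seven-ring phenol (7aS,8aS,7bS): 17 with C7b bonded to C10a of the 8a-aryl ring and the MOM group removed (free 13b-OH), via MOM ether 18 (not isolated)
Conditions: HCl (2 M), MeOH/CH2Cl2, 40 °C, high dilution
Reagents that add atoms: none
Why: Protonation at C8b gives the 2,4-dimethoxybenzyl cation at C7b, which the 8a-aryl ring captures in an intramolecular Friedel–Crafts alkylation (the ε-viniferin to ampelopsin B type closure); the fused dihydrofuran fixes the ring fold so that the new aryl group sits pseudo-axial, syn to H8a and away from the peri 11a-OMe (7bS, also the thermodynamic epimer of this reversible closure), while the same methanolic acid removes the MOM group.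

Step 9
Reactants: 19 seven-ring phenol (7aS,8aS,7bS); 20 methyl (S)-lactate
Product: 21 methyl (2R)-2-[(seven-ring core of 19)-13b-yloxy]propanoate
Conditions: PPh3, DIAD, THF, 0 °C to rt
Reagents that add atoms: none
Why: Mitsunobu etherification of the only free phenol inverts the lactate carbinol, so the (S)-lactate gives the (R)-aryloxypropanoate needed for unit c.

Step 10
Reactants: 21 methyl (2R)-2-[(seven-ring core of 19)-13b-yloxy]propanoate; 5 diethyl (3,5-dimethoxybenzyl)phosphonate
Product: 23 13b-O-[(2R,3E)-4-(3,5-dimethoxyphenyl)but-3-en-2-yl] ether of 19, via aryloxypropanal 22 (not isolated)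
Conditions: i-Bu2AlH (1.1 equiv), CH2Cl2, −78 °C; then 5 + KN(SiMe3)2 in THF, −78 °C to rt
Reagents that add atoms: none
Why: As in step 3, one-pot partial reduction and Horner–Wadsworth–Emmons olefination give the (E)-allyl aryl ether without isolating the epimerisable aldehyde.

Step 11
Reactants: 23 13b-O-[(2R,3E)-4-(3,5-dimethoxyphenyl)but-3-en-2-yl] ether of 19
Product: 25 14b-[(1R,2E)-1-(3,5-dimethoxyphenyl)but-2-en-1-yl] derivative of 19, via ortho-dienone 24 (not isolated)
Conditions: PhNEt2, 185 °C, sealed tube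
Reagents that add atoms: none
Why: The second aromatic Claisen rearrangement ([3,3]-sigmatropic, chair, methyl equatorial) transfers the (R)-ether stereocentre to C8c in the mirror-image sense of step 4 (8cR), and the shift is expected to favour C14b, which is para to the donor O11b, over C12b, which lies between the two oxygens.

Step 12
Reactants: 25 14b-[(1R,2E)-1-(3,5-dimethoxyphenyl)but-2-en-1-yl] derivative of 19
Product: 28 lactol (8cR): 19 with a C14b–C8c(3,5-dimethoxyphenyl)–C7c(OH)–O13b ring (both C7c epimers), via glycol 26 (not isolated), via hydroxy aldehyde 27 (not isolated)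
Conditions: OsO4 (2 mol%), NaIO4, 2,6-lutidine, dioxane/H2O, rt
Reagents that add atoms: sodium periodate, [Na+].[O-]I(=O)(=O)=O (oxygen passed on by the OsO4 catalyst)
Why: Lemieux–Johnson cleavage of the only alkene gives the aldehyde, held as its lactol so that C8c does not epimerise.

Step 13
Reactants: 28 lactol (8cR); 13 4-methoxyphenylmagnesium bromide
Product: 30 octa-O-methyl ether of the target (7aS,8aS,7bS,7cR,8cR), via diol 29 (not isolated)
Conditions: 13 (3 equiv), CeCl3, THF, −78 to 0 °C; cold 1 M HCl quench; then p-TsOH·H2O (10 mol%), CH2Cl2, 0 °C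
Reagents that add atoms: none
Why: Organocerium addition to the ring-opened aldehyde and acid-mediated SN1 cycloetherification give the 2,3-trans dihydrofuran, so C7c is set by C8c.

Step 14
Reactants: 30 octa-O-methyl ether of the target
Product: 31 target CNP0154047.3
Conditions: BBr3 (24 equiv), CH2Cl2, −78 °C to rt; then MeOH/H2O
Reagents that add atoms: none
Why: Lewis-acid ether cleavage removes all eight aryl methyl groups; the C8 and C7b centres cannot epimerise and any reversible opening of a dihydrofuran at C7 recloses to the trans isomer.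

**Compound list**

1 | 5-bromoresorcinol | Oc1cc(O)cc(Br)c1 | starting material
2 | methyl (R)-lactate | C[C@@H](O)C(=O)OC | starting material
3 | methyl (2S)-2-(3-bromo-5-hydroxyphenoxy)propanoate | C[C@H](Oc1cc(O)cc(Br)c1)C(=O)OC | intermediate
4 | methyl (2S)-2-[3-bromo-5-(methoxymethoxy)phenoxy]propanoate | C[C@H](Oc1cc(OCOC)cc(Br)c1)C(=O)OC | intermediate
5 | diethyl (3,5-dimethoxybenzyl)phosphonate | CCOP(=O)(Cc1cc(OC)cc(OC)c1)OCC | starting material
6 | (2S)-2-[3-bromo-5-(methoxymethoxy)phenoxy]propanal | C[C@H](Oc1cc(OCOC)cc(Br)c1)C=O | intermediate (not isolated)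
7 | 1-bromo-3-{[(2S,3E)-4-(3,5-dimethoxyphenyl)but-3-en-2-yl]oxy}-5-(methoxymethoxy)benzene | C[C@H](Oc1cc(OCOC)cc(Br)c1)/C=C/c1cc(OC)cc(OC)c1 | intermediate
8 | 5-bromo-6-[(1R,2E)-1-(3,5-dimethoxyphenyl)but-2-en-1-yl]-3-(methoxymethoxy)cyclohexa-2,4-dien-1-one (ring C6 epimer not specified; side-chain carbon has the geometry of 9, the descriptor differs only through CIP ranking) | C/C=C/[C@@H](c1cc(OC)cc(OC)c1)C1C(=O)C=C(OCOC)C=C1Br | intermediate (not isolated)
9 | 3-bromo-2-[(1S,2E)-1-(3,5-dimethoxyphenyl)but-2-en-1-yl]-5-(methoxymethoxy)phenol | C/C=C/[C@@H](c1cc(OC)cc(OC)c1)c1c(O)cc(OCOC)cc1Br | intermediate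
10 | 3-bromo-2-[(1S)-1-(3,5-dimethoxyphenyl)-2,3-dihydroxybutyl]-5-(methoxymethoxy)phenol (glycol carbons not specified) | CC(O)C(O)[C@@H](c1cc(OC)cc(OC)c1)c1c(O)cc(OCOC)cc1Br | intermediate (not isolated)
11 | (2S)-2-[2-bromo-6-hydroxy-4-(methoxymethoxy)phenyl]-2-(3,5-dimethoxyphenyl)acetaldehyde | O=C[C@@H](c1cc(OC)cc(OC)c1)c1c(O)cc(OCOC)cc1Br | intermediate (not isolated)
12 | (3S)-4-bromo-3-(3,5-dimethoxyphenyl)-6-(methoxymethoxy)-2,3-dihydro-1-benzofuran-2-ol (both C2 epimers) | OC1Oc2cc(OCOC)cc(Br)c2[C@@H]1c1cc(OC)cc(OC)c1 | intermediate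
13 | 4-methoxyphenylmagnesium bromide | COc1ccc([Mg]Br)cc1 | starting material
14 | 3-bromo-2-[(1S)-1-(3,5-dimethoxyphenyl)-2-hydroxy-2-(4-methoxyphenyl)ethyl]-5-(methoxymethoxy)phenol (carbinol epimers) | COc1ccc(C(O)[C@@H](c2cc(OC)cc(OC)c2)c2c(O)cc(OCOC)cc2Br)cc1 | intermediate (not isolated)
15 | (2S,3S)-4-bromo-3-(3,5-dimethoxyphenyl)-2-(4-methoxyphenyl)-6-(methoxymethoxy)-2,3-dihydro-1-benzofuran | COc1ccc([C@H]2Oc3cc(OCOC)cc(Br)c3[C@@H]2c2cc(OC)cc(OC)c2)cc1 | intermediate
16 | 2,4-dimethoxystyrene | C=Cc1ccc(OC)cc1OC | starting material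
17 | (2S,3S)-3-(3,5-dimethoxyphenyl)-4-[(E)-2-(2,4-dimethoxyphenyl)ethenyl]-2-(4-methoxyphenyl)-6-(methoxymethoxy)-2,3-dihydro-1-benzofuran | COc1ccc([C@H]2Oc3cc(OCOC)cc(/C=C/c4ccc(OC)cc4OC)c3[C@@H]2c2cc(OC)cc(OC)c2)cc1 | intermediate
18 | 13b-O-methoxymethyl ether of 19 | COc1ccc([C@H]2Oc3cc(OCOC)cc4c3[C@@H]2c2cc(OC)cc(OC)c2[C@H](c2ccc(OC)cc2OC)C4)cc1 | intermediate (not isolated)
19 | seven-ring phenol (7aS,8aS,7bS): trans-2,3-diaryl dihydrofuran fused at C10b/C11b; C7b (H, 2,4-dimethoxyphenyl) bonded to C10a of the 8a-aryl ring and through CH2-8b to C9b; OMe on the 7a-, 8a- and 7b-aryl rings; free OH on C13b | COc1ccc([C@H]2Oc3cc(O)cc4c3[C@@H]2c2cc(OC)cc(OC)c2[C@H](c2ccc(OC)cc2OC)C4)cc1 | intermediate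
20 | methyl (S)-lactate | C[C@H](O)C(=O)OC | starting material
21 | methyl (2R)-2-[(seven-ring core of 19)-13b-yloxy]propanoate | COc1ccc([C@H]2Oc3cc(O[C@H](C)C(=O)OC)cc4c3[C@@H]2c2cc(OC)cc(OC)c2[C@H](c2ccc(OC)cc2OC)C4)cc1 | intermediate
22 | (2R)-2-[(seven-ring core of 19)-13b-yloxy]propanal | COc1ccc([C@H]2Oc3cc(O[C@H](C)C=O)cc4c3[C@@H]2c2cc(OC)cc(OC)c2[C@H](c2ccc(OC)cc2OC)C4)cc1 | intermediate (not isolated)
23 | 13b-O-[(2R,3E)-4-(3,5-dimethoxyphenyl)but-3-en-2-yl] ether of 19 | COc1ccc([C@H]2Oc3cc(O[C@H](C)/C=C/c5cc(OC)cc(OC)c5)cc4c3[C@@H]2c2cc(OC)cc(OC)c2[C@H](c2ccc(OC)cc2OC)C4)cc1 | intermediate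
24 | ortho-dienone tautomer of 25 (C13b=O, C14b sp3, its configuration not specified; side-chain carbon has the geometry of 25, CIP descriptor 1S) | COc1ccc([C@H]2OC3=CC(=O)C([C@@H](c5cc(OC)cc(OC)c5)/C=C/C)C4=C3[C@@H]2c2cc(OC)cc(OC)c2[C@H](c2ccc(OC)cc2OC)C4)cc1 | intermediate (not isolated)
25 | 14b-[(1R,2E)-1-(3,5-dimethoxyphenyl)but-2-en-1-yl] derivative of 19 | COc1ccc([C@H]2Oc3cc(O)c([C@@H](c5cc(OC)cc(OC)c5)/C=C/C)c4c3[C@@H]2c2cc(OC)cc(OC)c2[C@H](c2ccc(OC)cc2OC)C4)cc1 | intermediate
26 | 14b-[(1R)-1-(3,5-dimethoxyphenyl)-2,3-dihydroxybutyl] derivative of 19 (glycol carbons not specified) | COc1ccc([C@H]2Oc3cc(O)c([C@@H](c5cc(OC)cc(OC)c5)C(O)C(O)C)c4c3[C@@H]2c2cc(OC)cc(OC)c2[C@H](c2ccc(OC)cc2OC)C4)cc1 | intermediate (not isolated)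
27 | (2R)-2-(3,5-dimethoxyphenyl)-2-[(seven-ring core of 19)-14b-yl]acetaldehyde | COc1ccc([C@H]2Oc3cc(O)c([C@@H](c5cc(OC)cc(OC)c5)C=O)c4c3[C@@H]2c2cc(OC)cc(OC)c2[C@H](c2ccc(OC)cc2OC)C4)cc1 | intermediate (not isolated)
28 | lactol (8cR): 19 with ring C14b–C8c(3,5-dimethoxyphenyl)–C7c(OH)–O13b (both C7c epimers) | COc1ccc([C@H]2Oc3cc4c(c5c3[C@@H]2c2cc(OC)cc(OC)c2[C@H](c2ccc(OC)cc2OC)C5)[C@@H](c2cc(OC)cc(OC)c2)C(O)O4)cc1 | intermediate
29 | 14b-[(1R)-1-(3,5-dimethoxyphenyl)-2-hydroxy-2-(4-methoxyphenyl)ethyl] derivative of 19 (carbinol epimers) | COc1ccc([C@H]2Oc3cc(O)c([C@@H](c5cc(OC)cc(OC)c5)C(O)c5ccc(OC)cc5)c4c3[C@@H]2c2cc(OC)cc(OC)c2[C@H](c2ccc(OC)cc2OC)C4)cc1 | intermediate (not isolated)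
30 | octa-O-methyl ether of the target (7aS,8aS,7bS,7cR,8cR) | COc1ccc([C@H]2Oc3cc4c(c5c3[C@@H]2c2cc(OC)cc(OC)c2[C@H](c2ccc(OC)cc2OC)C5)[C@@H](c2cc(OC)cc(OC)c2)[C@H](c2ccc(OC)cc2)O4)cc1 | intermediate
31 | CNP0154047.3 (7aS,8aS,7bS,7cR,8cR) | Oc1ccc([C@H]2Oc3cc4c(c5c3[C@@H]2c2cc(O)cc(O)c2[C@H](c2ccc(O)cc2O)C5)[C@@H](c2cc(O)cc(O)c2)[C@H](c2ccc(O)cc2)O4)cc1 | target

**Step count**

Total: 14 steps. Longest linear sequence: 14 steps (1 to 31).

**The three steps most likely to fail**

Step 8 (Friedel–Crafts ring closure). The open-chain cation from 17 may dimerise, may be diverted by ionisation of the dihydrofuran C7a–O bond, or may close to the wrong C7b epimer. The fallback builds the ring before the 7b-aryl ring is present. It sets out from bromide 15: Suzuki coupling with commercial (E)-2-ethoxyvinylboronic acid pinacol ester (Pd(PPh3)4, K3PO4, dioxane/H2O, 90 °C) gives (2S,3S)-3-(3,5-dimethoxyphenyl)-4-[(E)-2-ethoxyethenyl]-2-(4-methoxyphenyl)-6-(methoxymethoxy)-2,3-dihydro-1-benzofuran F1. F1 is then treated with the acid of step 8 in the presence of 1,3-dimethoxybenzene (2 equiv). The oxocarbenium ion from the enol ether is arylated twice: once by the 8a-aryl ring, which closes the seven-membered ring, and once by C4 of 1,3-dimethoxybenzene, which becomes the 7b-aryl ring and enters the cyclic cation from the open convex face, that is pseudo-axially. The MOM group is lost in the same pot and the route is rejoined at 19.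

Step 10 (one-pot reduction/olefination on the advanced ester). Over-reduction, slow collapse of the aluminium hemiacetal with the semi-stabilised phosphonate anion, or epimerisation of aldehyde 22 would each cost material or optical purity. The fallback makes the allylic alcohol separately and sets out from 19 and 20. Lactate 20 is silylated (TBSCl, imidazole, DMF) to methyl (2S)-2-[(tert-butyldimethylsilyl)oxy]propanoate F2, reduced (i-Bu2AlH, CH2Cl2, −78 °C) to (2S)-2-[(tert-butyldimethylsilyl)oxy]propanal F3, olefinated with 5 (KN(SiMe3)2, THF) to tert-butyl{[(2S,3E)-4-(3,5-dimethoxyphenyl)but-3-en-2-yl]oxy}dimethylsilane F4 and desilylated (n-Bu4NF, THF) to (2S,3E)-4-(3,5-dimethoxyphenyl)but-3-en-2-ol F5. Mitsunobu coupling of F5 with phenol 19 (PPh3, DIAD, toluene, 0 °C) inverts the carbinol and gives the (R)-ether 23 directly, by-passing 21 and 22.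

Step 11 (second Claisen rearrangement). No bromine steers this shift, so attack at C12b (between the two oxygens) may compete with attack at C14b; I expect roughly 2–4:1 in favour of C14b, and the isomers must be separated. If C12b predominates, the sigmatropic step is given up for unit c. The fallback sets out from phenol 19, which is iodinated ortho to the hydroxyl and para to O11b (I2, NaHCO3, THF/H2O, 0 °C) to give the 14b-iodo derivative of 19 F6; any C12b iodide is removed at this stage. F6 is annulated with commercial (E)-3,4',5-trimethoxystilbene in a Pd(OAc)2/Ag2CO3 oxyarylation (acetone, 60 °C): the aryl–palladium species adds so that C14b bonds to the carbon carrying the 3,5-dimethoxyphenyl group, and the phenol oxygen closes onto the p-methoxybenzylic carbon to give the 2,3-trans dihydrofuran. The route is rejoined at 30. Facial control then rests only on the stereocentres already present in 19, so 30 has to be separated from its 7c,8c-bis-epimer.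

**Further compounds**

F1 | step 8 | (2S,3S)-3-(3,5-dimethoxyphenyl)-4-[(E)-2-ethoxyethenyl]-2-(4-methoxyphenyl)-6-(methoxymethoxy)-2,3-dihydro-1-benzofuran | COc1ccc([C@H]2Oc3cc(OCOC)cc(/C=C/OCC)c3[C@@H]2c2cc(OC)cc(OC)c2)cc1
F2 | step 10 | methyl (2S)-2-[(tert-butyldimethylsilyl)oxy]propanoate | C[C@H](O[Si](C)(C)C(C)(C)C)C(=O)OC
F3 | step 10 | (2S)-2-[(tert-butyldimethylsilyl)oxy]propanal | C[C@H](O[Si](C)(C)C(C)(C)C)C=O
F4 | step 10 | tert-butyl{[(2S,3E)-4-(3,5-dimethoxyphenyl)but-3-en-2-yl]oxy}dimethylsilane | C[C@H](O[Si](C)(C)C(C)(C)C)/C=C/c1cc(OC)cc(OC)c1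
F5 | step 10 | (2S,3E)-4-(3,5-dimethoxyphenyl)but-3-en-2-ol | C[C@H](O)/C=C/c1cc(OC)cc(OC)c1
F6 | step 11 | 14b-iodo derivative of 19 | COc1ccc([C@H]2Oc3cc(O)c(I)c4c3[C@@H]2c2cc(OC)cc(OC)c2[C@H](c2ccc(OC)cc2OC)C4)cc1
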